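First product and bis adduct together stand at 13.1 % at the first reading of the west run, so for this flask I first have to ask where the rest of the charged substrate has gone.

| flask | substrate | reagent | remark | time |
|---|---|---|---|---|
| west | 10 mM | 15 mM | run made earlier |  |
| south-east | 10 mM | 23 mM | run made earlier |  |
| north-east | 15 mM | 10.5 mM | run made earlier |  |
| flask | 10 mM | 10.5 mM |  | 12 d |

| run | time / d | substrate / % | first product / % | bis adduct / % |
|---|---|---|---|---|
| west | 1.25 | 13.0 | 11.2 | 1.9 |
| west | 2.50 | 11.8 | 14.9 | 4.0 |
| west | 4.00 | 9.9 | 16.4 | 8.1 |
| west | 5.00 | 10.1 | 18.4 | 11.0 |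
| west | 6.00 | 8.8 | 18.2 | 13.0 |
| west | 8.00 | 7.3 | 17.9 | 15.7 |
| south-east | 0.500 | 12.7 | 10.1 | 2.2 |
| south-east | 1.25 | 11.5 | 14.0 | 3.5 |
| south-east | 2.50 | 10.2 | 17.3 | 10.3 |
| south-east | 4.00 | 8.7 | 19.6 | 16.1 |
| south-east | 6.00 | 6.9 | 18.8 | 23.8 |
| south-east | 8.00 | 5.3 | 16.2 | 26.9 |
| north-east | 1.25 | 13.4 | 6.6 | 0.6 |
| north-east | 3.00 | 12.7 | 12.2 | 2.6 |
| north-east | 4.00 | 11.0 | 13.2 | 2.9 |
| north-east | 6.00 | 10.7 | 16.1 | 4.4 |
| north-east | 8.00 | 10.5 | 17.2 | 5.7 |

(readings scatter by 0.5 percentage points)

1. substrate at 12 d, in percent of the substrate charged
2. first product at 12 d, in percent of the substrate charged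
3. bis adduct at 12 d, in percent of the substrate charged

- the numbers in the tables scatter by 0.5 percentage points (one standard deviation)

1. If substrate went to the two products and nowhere else, substrate and the two products would add up to the charge, but at that west reading they come to 26.1 %, so my reckoning needs more than the main steps.

2. I add a fast, reversible retreat of substrate into an unseen pool, its resting state. Taking substrate over everything not yet turned into the two products, the first readings of the west, south-east and north-east runs give 15.0 %, 14.5 % and 14.4 %, and I carry their mean 14.6 % as the free share.

3. Dividing the last west substrate reading by the free share gives substrate and pool together at 49.9 %, and with the two products 16.5 % is still missing, against 15.7 % of bis adduct. The south-east run is missing 20.7 % against 26.9 %, so I add a further unseen sink of roughly the size of bis adduct.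

4. This flask has the substrate charge of the west run, and its reagent charge times time is 1.05 times that of the last west reading, so as an estimate I borrow that reading's two products, count bis adduct double to cover the sink, and multiply what remains by the free share, which gives substrate near 7.42 %.

5. The forecast, whose substrate is higher than mine, gives 8.5 % substrate, 17.5 % first product and 10 % bis adduct, saying: “It should therefore run a little ahead of north-east and behind west.”

The flask gives 7.80 % substrate, 18.4 % first product and 11.7 % bis adduct. With the reagent charge moved to 7.41 mM or 13.3 mM, other charges and time held, bis adduct in this flask has shifted by 5 points. Divided by the free share, this substrate gives substrate and pool together at 53.4 %, and the flask holds 53.3 % as substrate and dormant form together at 12.0 d.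

    substrate + reagent → first product + by-product (k = 1.60 M⁻¹ h⁻¹)
    reagent + first product → bis adduct + by-product (k = 0.700 M⁻¹ h⁻¹)
    substrate + bis adduct → side product (k = 4.60 M⁻¹ h⁻¹)
    substrate ⇌ dormant form (K = 5.70, k = 0.470 h⁻¹)

For the neighbour with 18 mM of reagent, I borrow the last south-east reading, whose reagent charge times time that flask exceeds by a factor of 1.17, and the same reckoning gives 4.39 % substrate. Computed, that flask holds 4.60 % of substrate.

The runs are simulated with made-up constants; the scatter is artificial.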